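**Retrosynthetic overview**
1. The last C–C bond made is C3–CH2Ar, the quaternary carbinol. It comes from a light-driven decarboxylative C–H benzylation of the cis α-hydroxy-β-veratryl-γ-butyrolactone with the redox-active ester of O-silyl homovanillic acid. The C4 side chain sends the benzyl radical to the opposite face.
2. The butyrolactone is the only ring made that stays. The C4 carboxyl of (2S,3R)-3-veratrylmalic acid is reduced while the α-hydroxy acid end is masked as a dioxolanone, and the new alcohol then closes with loss of acetone.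
3. The C4–CH2Ar' bond comes from anti-selective dianion alkylation of diisopropyl (S)-malate with veratryl bromide. C2 of malate is the only stereocentre bought.
4. Ring order: temporary dioxolanone, then γ-lactone. Both arenes are bought.

Assumption: diisopropyl (S)-malate (made from L-malic acid), 3,4-dimethoxybenzyl bromide and homovanillic acid are catalogue items. The given SMILES reads as (3S,4S), with the benzyl groups trans and the OH cis to the C4 side chain.

**Step 1**
Reactants: 1 diisopropyl (S)-malate; 2 3,4-dimethoxybenzyl bromide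
Product: 4 diisopropyl (2S,3R)-3-(3,4-dimethoxybenzyl)-2-hydroxybutanedioate, via dilithio alkoxide-enolate 3 (not isolated)
Conditions: LiN(SiMe3)2 (2.2 equiv), THF, −78 → −20 °C, 1 h; 2 (1.1 equiv), −78 → −10 °C, 16 h; AcOH quench
Reagents that add atoms: none
Why: Fráter–Seebach alkylation, in which the lithium-chelated alkoxide-enolate 3 is attacked by the benzylic bromide on the face away from the carbinol substituent, so the bought C2 centre sets C3 as the anti (2S,3R) isomer (about 9:1) while the alkoxide blocks β-elimination.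

**Step 2**
Reactants: 4 diisopropyl (2S,3R)-3-(3,4-dimethoxybenzyl)-2-hydroxybutanedioate
Product: 5 (2S,3R)-3-(3,4-dimethoxybenzyl)-2-hydroxybutanedioic acid
Conditions: KOH (5 equiv), MeOH–H2O 3:1, reflux, 6 h; then 2 M HCl to pH 1
Reagents that add atoms: potassium hydroxide, [K+].[OH-]
Why: Ordinary ester saponification, in which both stereocentres hold because the α-proton of each carboxylate formed is no longer acidic.

**Step 3**
Reactants: 5 (2S,3R)-3-(3,4-dimethoxybenzyl)-2-hydroxybutanedioic acid
Product: 6 (2R)-3-(3,4-dimethoxyphenyl)-2-[(4S)-2,2-dimethyl-5-oxo-1,3-dioxolan-4-yl]propanoic acid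
Conditions: 2,2-dimethoxypropane (5 equiv), TsOH·H2O (5 mol %), acetone, rt, 16 h; recrystallise
Reagents that add atoms: 2,2-dimethoxypropane, COC(C)(C)OC
Why: Acid-catalysed transacetalisation closes the α-hydroxy acid to the five-membered dioxolanone rather than the six-membered alternative, masking C1 and the hydroxyl together, leaving only the C4 acid free, and letting one recrystallisation remove the minor syn isomer from step 1.

**Step 4**
Reactants: 6 (2R)-3-(3,4-dimethoxyphenyl)-2-[(4S)-2,2-dimethyl-5-oxo-1,3-dioxolan-4-yl]propanoic acid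
Product: 8 (3S,4S)-4-(3,4-dimethoxybenzyl)-3-hydroxyoxolan-2-one (OH cis to the benzyl group), via hydroxy dioxolanone 7 (not isolated)
Conditions: BH3·SMe2 (1.4 equiv), THF, 0 °C → rt, 4 h; MeOH quench, concentrate; TsOH·H2O (10 mol %), CH2Cl2, rt, 2 h
Reagents that add atoms: none
Why: Chemoselective borane reduction of the free acid beside the ester-like dioxolanone, followed by acid-catalysed transacylative lactonisation of the primary alcohol with loss of acetone, touches no bond at either stereocentre, so the anti diacid maps onto the cis (3S,4S) lactone.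

**Step 5**
Reactants: 9 homovanillic acid (4-hydroxy-3-methoxyphenylacetic acid)
Product: 11 2-[4-(tert-butyldimethylsilyloxy)-3-methoxyphenyl]acetic acid, via bis-silyl derivative 10 (not isolated)
Conditions: TBSCl (2.3 equiv), imidazole (5 equiv), DMF, rt, 12 h; then AcOH–THF–H2O 3:1:1, rt, 1 h
Reagents that add atoms: tert-butyldimethylsilyl chloride, CC(C)(C)[Si](C)(C)Cl
Why: Exhaustive silylation followed by selective hydrolysis of the much more labile silyl ester masks the phenolic O–H, which would otherwise be the weakest bond present in step 7, with a group that has no weak C–H bond.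

**Step 6**
Reactants: 11 2-[4-(tert-butyldimethylsilyloxy)-3-methoxyphenyl]acetic acid
Product: 12 1,3-dioxoisoindolin-2-yl 2-[4-(tert-butyldimethylsilyloxy)-3-methoxyphenyl]acetate
Conditions: N-hydroxyphthalimide (1.05 equiv), N,N'-diisopropylcarbodiimide (DIC, 1.1 equiv), DMAP (5 mol %), CH2Cl2, 0 °C → rt, 2 h; short silica plug
Reagents that add atoms: N-hydroxyphthalimide, O=C1c2ccccc2C(=O)N1O
Why: Carbodiimide (Steglich-type) esterification gives a crystalline redox-active ester that releases the benzyl radical on one-electron reduction.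

**Step 7**
Reactants: 8 (3S,4S)-4-(3,4-dimethoxybenzyl)-3-hydroxyoxolan-2-one; 12 1,3-dioxoisoindolin-2-yl 2-[4-(tert-butyldimethylsilyloxy)-3-methoxyphenyl]acetate
Product: 14 trachelogenin (3S,4S)-4-(3,4-dimethoxybenzyl)-3-hydroxy-3-(4-hydroxy-3-methoxybenzyl)oxolan-2-one, via O-TBS-trachelogenin 13 (not isolated)
Conditions: 12 (1.5 equiv, three portions), Ir[dF(CF3)ppy]2(dtbbpy)PF6 (1 mol %), quinuclidine (20 mol %), Bu4N(H2PO4) (25 mol %), degassed MeCN (0.1 M), 450 nm LEDs, 20 °C, 24 h; then Bu4NF (1.5 equiv), AcOH (1.5 equiv), 0 °C, 30 min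
Reagents that add atoms: none
Why: Proposed new method: a redox-neutral decarboxylative C–H benzylation of an α-hydroxy lactone by photoredox/hydrogen-atom-transfer catalysis, in which the excited trivalent iridium complex (+1.21 V vs SCE) oxidises quinuclidine (+1.10 V; the veratryl rings at about +1.3 to +1.4 V are spared or repaired by hole transfer to the amine), the divalent iridium formed (−1.37 V) reduces 12 (about −1.3 V) which loses phthalimide anion and CO2 to give the benzyl radical, the quinuclidinium radical cation abstracts the C3 hydrogen of 8 (the weakest C–H bond, captodative, mid-80s kcal/mol, made more hydridic by phosphate hydrogen-bonded to the fairly acidic O–H, and sitting on the open face anti to the C4 side chain), and the two radicals, born 1:1 in one closed cycle, cross-couple because the hindered captodative radical self-terminates slowly (persistent-radical effect); C3 is planar in the radical and the benzyl radical adds anti to the C4 veratrylmethyl group, so the malate-derived C4 centre re-sets C3 as the quaternary (3S) carbinol with trans benzyl groups (dr about 5–10:1 expected, minor epimer removed by chromatography), the enolisable α-keto lactone that would erase C4 is bypassed, and buffered fluoride then frees the phenol; the closest known reaction types are quinuclidine/phosphate α-C–H alkylation of alcohols with acrylates, ketyl–benzyl radical–radical coupling in photoredox benzylation of ketones, and carbene-catalysed decarboxylative coupling of aldehydes with redox-active esters.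

**Compound list**
1 | diisopropyl (S)-malate | CC(C)OC(=O)C[C@H](O)C(=O)OC(C)C | starting material
2 | 3,4-dimethoxybenzyl bromide | COc1ccc(CBr)cc1OC | starting material
3 | dilithio alkoxide-enolate of 1 (chelated geometry) | [Li+].[Li+].CC(C)OC(=O)[C@@H]([O-])/C=C(\[O-])OC(C)C | intermediate
4 | diisopropyl (2S,3R)-3-(3,4-dimethoxybenzyl)-2-hydroxybutanedioate | CC(C)OC(=O)[C@@H](O)[C@@H](Cc1ccc(OC)c(OC)c1)C(=O)OC(C)C | intermediate
5 | (2S,3R)-3-(3,4-dimethoxybenzyl)-2-hydroxybutanedioic acid | OC(=O)[C@@H](O)[C@@H](Cc1ccc(OC)c(OC)c1)C(=O)O | intermediate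
6 | (2R)-3-(3,4-dimethoxyphenyl)-2-[(4S)-2,2-dimethyl-5-oxo-1,3-dioxolan-4-yl]propanoic acid | CC1(C)OC(=O)[C@@H](O1)[C@@H](Cc2ccc(OC)c(OC)c2)C(=O)O | intermediate
7 | (5S)-5-[(2S)-1-(3,4-dimethoxyphenyl)-3-hydroxypropan-2-yl]-2,2-dimethyl-1,3-dioxolan-4-one | CC1(C)OC(=O)[C@@H](O1)[C@@H](Cc2ccc(OC)c(OC)c2)CO | intermediate
8 | (3S,4S)-4-(3,4-dimethoxybenzyl)-3-hydroxyoxolan-2-one (cis) | O[C@@H]1C(=O)OC[C@@H]1Cc2ccc(OC)c(OC)c2 | intermediate
9 | homovanillic acid | COc1cc(CC(=O)O)ccc1O | starting material
10 | tert-butyldimethylsilyl 2-[4-(tert-butyldimethylsilyloxy)-3-methoxyphenyl]acetate | COc1cc(CC(=O)O[Si](C)(C)C(C)(C)C)ccc1O[Si](C)(C)C(C)(C)C | intermediate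
11 | 2-[4-(tert-butyldimethylsilyloxy)-3-methoxyphenyl]acetic acid | COc1cc(CC(=O)O)ccc1O[Si](C)(C)C(C)(C)C | intermediate
12 | 1,3-dioxoisoindolin-2-yl 2-[4-(tert-butyldimethylsilyloxy)-3-methoxyphenyl]acetate | COc1cc(CC(=O)ON2C(=O)c3ccccc3C2=O)ccc1O[Si](C)(C)C(C)(C)C | intermediate
13 | (3S,4S)-3-[4-(tert-butyldimethylsilyloxy)-3-methoxybenzyl]-4-(3,4-dimethoxybenzyl)-3-hydroxyoxolan-2-one | COc1cc(C[C@@]2(O)C(=O)OC[C@@H]2Cc3ccc(OC)c(OC)c3)ccc1O[Si](C)(C)C(C)(C)C | intermediate
14 | trachelogenin, (3S,4S) | COc1cc(C[C@@]2(O)C(=O)OC[C@@H]2Cc2ccc(OC)c(OC)c2)ccc1O | target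

**Totals**
- Total step count: 7.
- Longest linear sequence: 5 steps (steps 1, 2, 3, 4 and 7). The side branch is steps 5 and 6.

**Steps most likely to fail**

**Step 7 (the new reaction).**
Four things could go wrong:
- Hydrogen abstraction may occur at a benzylic CH2, or at the ArCH2C(=O) position of 12, instead of at C3.
- Bibenzyl formation and disproportionation of the C3 radical may compete with cross-coupling.
- The amine may catalyse O-acylation of 8 by 12.
- The facial selectivity may be only modest.

The fallback uses known chemistry, sets out from 8 and comes back at 14. Commercial 4-benzyloxy-3-methoxybenzyl alcohol is treated with PBr3 (Et2O, 0 °C) to give 4-benzyloxy-3-methoxybenzyl bromide F1. Lactone 8 is doubly deprotonated with LiN(iPr)2 (2.3 equiv, THF–DMPU, −78 °C) to the dilithium enediolate F2. F2 is alkylated by F1 anti to the C4 side chain (AcOH quench) to give O-benzyltrachelogenin F3. Hydrogenolysis (H2, 10% Pd/C, EtOAc–EtOH, rt) then gives 14.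

**Step 1.**
The electron-rich bromide 2 is labile, O-alkylation can compete, and the anti:syn ratio may fall. The fallback sets out from 1 (through dianion 3) and comes back at 5. Aldol addition of 3 to 3,4-dimethoxybenzaldehyde (−78 °C) with lactonisation onto the C1 ester in the flask gives isopropyl (3S,4S)-2-(3,4-dimethoxyphenyl)-4-hydroxy-5-oxooxolane-3-carboxylate F4. Both benzylic epimers of F4 are usable. Hydrogenolysis of the benzylic C–O bond (H2, 10% Pd/C, AcOH, 50 °C) opens it to (2S,3R)-3-(3,4-dimethoxybenzyl)-2-hydroxy-4-oxo-4-(propan-2-yloxy)butanoic acid F5. Saponification of F5 as in step 2 gives 5.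

**Step 4.**
The α-branched acid may reduce slowly, and borane may start to attack the dioxolanone. The fallback sets out from 6 and comes back at 7. Compound 6 is activated with isobutyl chloroformate and N-methylmorpholine (THF, −15 °C) as the mixed carbonic anhydride F6. F6 is reduced at once with NaBH4 (THF–H2O, 0 °C) to 7. Compound 7 is lactonised to 8 with TsOH as in step 4.

**Further compounds**
F1 | step 7 | 4-benzyloxy-3-methoxybenzyl bromide | COc1cc(CBr)ccc1OCc2ccccc2
F2 | step 7 | dilithium enediolate of 8 | [Li+].[Li+].[O-]C1=C([O-])OC[C@@H]1Cc2ccc(OC)c(OC)c2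
F3 | step 7 | (3S,4S)-3-(4-benzyloxy-3-methoxybenzyl)-4-(3,4-dimethoxybenzyl)-3-hydroxyoxolan-2-one | COc1cc(C[C@@]2(O)C(=O)OC[C@@H]2Cc3ccc(OC)c(OC)c3)ccc1OCc4ccccc4
F4 | step 1 | isopropyl (3S,4S)-2-(3,4-dimethoxyphenyl)-4-hydroxy-5-oxooxolane-3-carboxylate (C2 epimers) | CC(C)OC(=O)[C@@H]1C(c2ccc(OC)c(OC)c2)OC(=O)[C@H]1O
F5 | step 1 | (2S,3R)-3-(3,4-dimethoxybenzyl)-2-hydroxy-4-oxo-4-(propan-2-yloxy)butanoic acid | OC(=O)[C@@H](O)[C@@H](Cc1ccc(OC)c(OC)c1)C(=O)OC(C)C
F6 | step 4 | mixed isobutyl carbonic anhydride of 6 | CC1(C)OC(=O)[C@@H](O1)[C@@H](Cc2ccc(OC)c(OC)c2)C(=O)OC(=O)OCC(C)C
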